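**Retrosynthetic overview**

1. Feature: number the cyclopentane C1 (CO2H, butenolide), C2 (spiro), C3, C4 (side chain), C5. A bond between the butenolide carbonyl carbon (C7) and the lactol carbon of the spiro γ-lactone (C8) would make C1–C6–C7–C8–C9–C2 a six-membered ring cis-fused to the cyclopentane. At the alkene level this is a meso cis-1,2-diacid, and the spiro lactone is the C2 carboxyl closed onto C8.
2. Key disconnection: the spiro γ-lactone C–O bond and a trans C7–Br bond come from enantioselective bromolactonisation of meso diacid 14. Diacid 14 comes from a butadiene Diels–Alder reaction on cyclopentene anhydride 10 (TMM [3+2] on dimethyl fumarate, hydroboration, dehydrogenation).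
3. Ring cut: C7–Br to C7=O, Baeyer–Villiger insertion of oxygen into C7–C8, then methanolysis to the masked lactol and the C1 CH2CO2Me arm (C6–C7).
4. Butenolide: aldol of that arm with (S)-2-silyloxyoctanal, lactonisation, dehydration. Dihydropyranone: C4 CH2OSi to CHO, syn-selective alkoxyallylboration, chain extension, Z-olefination, lactonisation during the final acidolysis.
5. Ring order: cyclopentane, temporary cyclohexene, spiro γ-lactone, (six-membered carbocycle opened), butenolide, dihydropyranone.

Key step: step 9

Remark 1: the lactol (acyl hemiacetal) carbon equilibrates through the open aldehyde–acid, so the drawn epimer is taken to be the one the free compound adopts; masked intermediates are carried as epimer mixtures at that carbon.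
Remark 2: of the hydroquinidine and hydroquinine 1,4-phthalazinediyl diethers, the pseudoenantiomer that selects the carboxyl group that leads to the drawn enantiomer is the one used.

**Route**

Step 1
Reactants: 1 dimethyl fumarate; 2 2-[(trimethylsilyl)methyl]allyl acetate
Product: 3 (±)-dimethyl trans-4-methylenecyclopentane-1,2-dicarboxylate
Conditions: Pd(OAc)2 (5 mol %), P(OiPr)3 (30 mol %), THF, reflux
Reagents that add atoms: none
Why: Palladium-catalysed trimethylenemethane [3+2] cycloaddition, in which the zwitterionic Pd–TMM complex adds to the electron-poor alkene by Michael addition and ring closure, so the trans geometry of the fumarate should be carried into the racemic trans diester.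

Step 2
Reactants: 3 (±)-dimethyl trans-4-methylenecyclopentane-1,2-dicarboxylate
Product: 5 (±)-dimethyl trans-4-(hydroxymethyl)cyclopentane-1,2-dicarboxylate, via B-alkyl-9-BBN adduct 4 (not isolated)
Conditions: 9-BBN (9-borabicyclo[3.3.1]nonane), THF, 0 °C to rt; then NaBO3·4H2O, H2O, rt
Reagents that add atoms: sodium perborate, [Na+].[O-]OB=O
Why: Anti-Markovnikov hydroboration–oxidation of the 1,1-disubstituted exocyclic alkene, which 9-BBN attacks without touching the esters; C4 is not a stereocentre in the trans diester, so no isomers arise.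

Step 3
Reactants: 5 (±)-dimethyl trans-4-(hydroxymethyl)cyclopentane-1,2-dicarboxylate
Product: 6 (±)-dimethyl trans-4-[(tert-butyldiphenylsilyloxy)methyl]cyclopentane-1,2-dicarboxylate
Conditions: TBDPSCl, imidazole, DMF, rt
Reagents that add atoms: tert-butyl(chloro)diphenylsilane, CC(C)(C)[Si](Cl)(c1ccccc1)c1ccccc1
Why: Silylation of a primary alcohol; the TBDPS ether is chosen because it should survive the enolate, thermal, radical and mildly acidic steps that follow.

Step 4
Reactants: 6 (±)-dimethyl trans-4-[(tert-butyldiphenylsilyloxy)methyl]cyclopentane-1,2-dicarboxylate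
Product: 8 dimethyl 4-[(tert-butyldiphenylsilyloxy)methyl]cyclopent-1-ene-1,2-dicarboxylate, via dilithium bis-enolate 7 (not isolated)
Conditions: LiN(iPr)2 (2.3 equiv), THF, −78 to 0 °C; then I2, −78 °C
Reagents that add atoms: none
Why: Oxidation of a vicinal diester bis-enolate with iodine (dehydrogenation of a succinate-type dianion) should give the tetrasubstituted, doubly conjugated alkene and removes both ester stereocentres.

Step 5
Reactants: 8 dimethyl 4-[(tert-butyldiphenylsilyloxy)methyl]cyclopent-1-ene-1,2-dicarboxylate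
Product: 9 4-[(tert-butyldiphenylsilyloxy)methyl]cyclopent-1-ene-1,2-dicarboxylic acid
Conditions: LiOH, THF/MeOH/H2O, rt; then 1 M HCl
Reagents that add atoms: lithium hydroxide, [Li+].[OH-]
Why: Saponification of the conjugated diester; the primary TBDPS ether is stable to aqueous hydroxide at room temperature.

Step 6
Reactants: 9 4-[(tert-butyldiphenylsilyloxy)methyl]cyclopent-1-ene-1,2-dicarboxylic acid
Product: 10 4-[(tert-butyldiphenylsilyloxy)methyl]cyclopent-1-ene-1,2-dicarboxylic anhydride
Conditions: Ac2O, 80 °C
Reagents that add atoms: none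
Why: Dehydrative cyclisation of a cis-locked 1,2-diacid to the five-membered cyclic anhydride, a planar and strongly activated dienophile.

Step 7
Reactants: 10 4-[(tert-butyldiphenylsilyloxy)methyl]cyclopent-1-ene-1,2-dicarboxylic anhydride; 11 3-sulfolene
Product: 13 meso 8-[(tert-butyldiphenylsilyloxy)methyl]-cis-bicyclo[4.3.0]non-3-ene-1,6-dicarboxylic anhydride (arm cis to the anhydride carbonyls), via buta-1,3-diene 12 (not isolated)
Conditions: 3-sulfolene (3 equiv), hydroquinone (cat.), toluene, 125 °C, sealed tube
Reagents that add atoms: none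
Why: Diels–Alder reaction of butadiene (from cheletropic loss of SO2) with the maleic-type anhydride; suprafacial addition fixes the cis fusion, and the diene should approach the planar dienophile anti to the C4 silyloxymethyl arm, leaving the arm cis to both carbonyl groups (any syn adduct would be removed here by crystallisation).

Step 8
Reactants: 13 meso propellane anhydride
Product: 14 meso 8-[(tert-butyldiphenylsilyloxy)methyl]-cis-bicyclo[4.3.0]non-3-ene-1,6-dicarboxylic acid (arm cis to both CO2H)
Conditions: NaOH, THF/H2O, rt; then 1 M HCl, 0 °C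
Reagents that add atoms: sodium hydroxide, [Na+].[OH-]
Why: Hydroxide opening of the cyclic anhydride and cold acidification give the meso diacid (mirror plane through the arm-bearing carbon and the midpoint of the alkene), which is used at once because tetrasubstituted succinic acids re-close on heating.

Step 9
Reactants: 14 meso diacid
Product: 15 bromo γ-lactone acid (C2 carboxyl closed on C8 as a 6-oxabicyclo[3.2.1]octan-7-one, Br on C7 trans to the lactone oxygen, free C1 CO2H)
Conditions: NBS (1.1 equiv), hydroquinidine or hydroquinine 1,4-phthalazinediyl diether [(DHQD)2PHAL or (DHQ)2PHAL] (10 mol %, pseudoenantiomer chosen to give 15), CHCl3/toluene (1:2), −40 °C, dark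
Reagents that add atoms: N-bromosuccinimide, O=C1CCC(=O)N1Br
Why: NBS transfers Br+ reversibly to either face of the cyclohexene, but only the bromonium ion on the face anti to the carboxyl groups can be opened, and it is opened from the back by the carboxylate that is ion-paired to the quinuclidine nitrogen of the catalyst. The closest known reaction type is the cinchona-alkaloid-catalysed enantioselective bromolactonisation of alkenoic acids, including desymmetrising variants, together with the racemic halolactonisation of cis-cyclohex-4-ene-1,2-dicarboxylic acids. The one ring closed is the bridged γ-lactone, formed by 5-exo opening of the bromonium ion; the 6-endo closure to a bicyclo[2.2.2] δ-lactone is disfavoured by strain. The C8–O and C7–Br centres follow from anti addition (oxygen delivered on the face of its own carboxyl, bromine trans to it), while C1, C2 and C4, already fixed relative to one another, become absolute through the catalyst's choice between the two enantiotopic carboxyl groups. The step therefore needs only this group selection: the mirror plane of 14 makes the two possible 5-exo closures enantiomeric, each carboxyl can reach only its nearer alkene carbon, and the rigid cis-diacid geometry secures regio- and diastereocontrol, so the chiral ion pair alone decides the enantiomer.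

Step 10
Reactants: 15 bromo γ-lactone acid
Product: 16 tert-butyl ester of 15
Conditions: tBuOC(=NH)CCl3, CH2Cl2/cyclohexane, rt
Reagents that add atoms: tert-butyl 2,2,2-trichloroacetimidate, CC(C)(C)OC(=N)C(Cl)(Cl)Cl
Why: O-Alkylation of the carboxylic acid by the imidate proceeds through the tert-butyl cation and so is insensitive to the neopentyl hindrance at C1; the ester has no α-hydrogen and is removed by acid at the end.

Step 11
Reactants: 16 bromo lactone tert-butyl ester
Product: 18 C7 hydroxy lactone tert-butyl ester (epimer mixture at C7), via C7 hydroperoxide 17 (not isolated)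
Conditions: Bu3SnH (slow addition), azobisisobutyronitrile (cat.), dry air, toluene, 60 °C
Reagents that add atoms: dioxygen, O=O
Why: Radical oxygenation of an alkyl halide (halogen abstraction by the stannyl radical, trapping of the secondary radical by O2, reduction of the hydroperoxide by the tin hydride), a known way to turn halolactones into hydroxy lactones where backside displacement is blocked; the C7 configuration is of no consequence.

Step 12
Reactants: 18 C7 hydroxy lactone
Product: 19 C7 keto lactone (α-acyloxy ketone)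
Conditions: Dess–Martin periodinane, CH2Cl2, rt
Reagents that add atoms: none
Why: Dess–Martin oxidation of the secondary alcohol; enolisation toward the bridgehead C8 is excluded by Bredt's rule, so that centre is safe.

Step 13
Reactants: 19 C7 keto lactone
Product: 20 seven-membered acylal lactone (oxygen inserted between C7 and C8)
Conditions: mCPBA, CH2Cl2, 0 °C to rt
Reagents that add atoms: 3-chloroperbenzoic acid, OOC(=O)c1cccc(Cl)c1
Why: Baeyer–Villiger oxidation in which the secondary, oxygen-bearing bridgehead carbon C8 should migrate with retention in preference to the primary C6, so oxygen enters exactly the C–C bond that is absent from the target.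

Step 14
Reactants: 20 acylal lactone
Product: 22 methyl acetal of the spiro γ-lactone lactol with CH2CO2Me and CO2tBu on C1 (epimer mixture at the acetal carbon), via lactol methyl ester 21 (not isolated)
Conditions: camphorsulfonic acid (cat.), HC(OMe)3, MeOH, rt
Reagents that add atoms: methanol, CO; trimethyl orthoformate, COC(OC)OC
Why: Acid-catalysed transesterification at the less hindered acyl group of the acylal frees the lactol, and Fischer-type acetalisation in the same pot converts it into the methyl pseudo-ester, a mask that tolerates the enolate chemistry to come.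

Step 15
Reactants: 23 (S)-octane-1,2-diol
Product: 24 (S)-1,2-bis(triethylsilyloxy)octane
Conditions: TESCl, imidazole, DMF, 0 °C to rt
Reagents that add atoms: chlorotriethylsilane, CC[Si](Cl)(CC)CC
Why: Exhaustive silylation of the diol under standard conditions.

Step 16
Reactants: 24 (S)-1,2-bis(triethylsilyloxy)octane
Product: 26 (S)-2-(triethylsilyloxy)octanal, via alkoxysulfonium chloride 25 (not isolated)
Conditions: (COCl)2, DMSO, CH2Cl2, −78 to −40 °C; then Et3N, −78 °C to rt
Reagents that add atoms: none
Why: Swern conditions cleave and oxidise a primary triethylsilyl ether selectively (known oxidative deprotection of primary TES ethers), leaving the secondary silyl ether and its stereocentre untouched.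

Step 17
Reactants: 22 methyl acetal ester; 26 (S)-2-(triethylsilyloxy)octanal
Product: 28 aldol adduct (β-hydroxy-γ-silyloxy methyl ester, mixture at the two new centres), via lithium ester enolate 27 (not isolated)
Conditions: LiN(iPr)2, THF, −78 °C; then 26, −78 °C; AcOH quench
Reagents that add atoms: none
Why: Aldol addition of the lithium enolate of the only enolisable ester to the α-silyloxy aldehyde; both new centres are removed later, and the (S) centre of the aldehyde becomes C5 of the butenolide.

Step 18
Reactants: 28 aldol adduct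
Product: 30 β-hydroxy γ-lactone (3-substituted 4-hydroxy-5-hexyl-dihydrofuran-2-one), via desilylated diol ester 29 (not isolated)
Conditions: pyridinium p-toluenesulfonate, MeOH, rt; then pyridinium p-toluenesulfonate, toluene, 60 °C
Reagents that add atoms: none
Why: Mild acid removes the labile secondary TES ether while the TBDPS ether, the tert-butyl ester and the methyl acetal persist, and acid-catalysed lactonisation of the γ-hydroxy methyl ester closes the five-membered ring.

Step 19
Reactants: 30 β-hydroxy γ-lactone
Product: 32 butenolide (3-substituted (S)-5-hexylfuran-2(5H)-one) with C4 CH2OTBDPS, via β-mesylate 31 (not isolated)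
Conditions: MsCl, Et3N, CH2Cl2, 0 °C to rt
Reagents that add atoms: none
Why: Mesylation and E1cB elimination of the β-mesyloxy lactone complete the aldol–lactonisation–dehydration butenolide annulation; the mild amine base should leave the γ-stereocentre intact.

Step 20
Reactants: 32 butenolide TBDPS ether
Product: 33 primary alcohol (C4 CH2OH)
Conditions: HF·pyridine, pyridine, THF, 0 °C to rt
Reagents that add atoms: none
Why: Fluoride-mediated silyl ether cleavage under buffered, weakly acidic conditions avoids base-induced epimerisation of the butenolide and translactonisation by the freed alcohol.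

Step 21
Reactants: 33 primary alcohol
Product: 34 C4 aldehyde
Conditions: Dess–Martin periodinane, CH2Cl2, 0 °C
Reagents that add atoms: none
Why: Dess–Martin oxidation under non-basic conditions gives the α-branched aldehyde, which is used directly so that C4 does not epimerise.

Step 22
Reactants: 35 allyl alcohol; 36 chloromethyl methyl ether
Product: 37 allyl methoxymethyl ether
Conditions: iPr2NEt, CH2Cl2, 0 °C to rt
Reagents that add atoms: none
Why: O-Alkylation of the alcohol with the α-chloro ether (MOM protection) under amine base.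

Step 23
Reactants: 34 C4 aldehyde; 37 allyl methoxymethyl ether
Product: 41 syn (S,S) homoallylic alcohol C4–CH(OH)–CH(OMOM)–CH=CH2, via (Z)-3-(methoxymethoxy)allyllithium 38 (not isolated), via B-alkoxyallyl-diisopinocampheylborane 39 (not isolated), via borinate ester 40 (not isolated)
Conditions: 37, sec-BuLi, THF, −78 °C; (+)-Ipc2BOMe; BF3·OEt2; then 34, −78 °C; then NaBO3·4H2O, THF/H2O, rt
Reagents that add atoms: none
Why: Brown (Z)-γ-alkoxyallylboration through a chair Zimmerman–Traxler transition state, in which the Z geometry gives the syn 1,2-diol monoether and the isopinocampheyl groups derived from (−)-α-pinene direct attack to the Re face of the aldehyde, so both carbinol centres are set (S,S) under reagent control.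

Step 24
Reactants: 41 syn homoallylic alcohol
Product: 42 TBS ether of 41
Conditions: TBSOTf, 2,6-lutidine, CH2Cl2, −78 to 0 °C
Reagents that add atoms: tert-butyldimethylsilyl trifluoromethanesulfonate, CC(C)(C)[Si](C)(C)OS(=O)(=O)C(F)(F)F
Why: Silylation of the hindered secondary alcohol with the silyl triflate; the protection prevents lactol formation when the chain end is later oxidised.

Step 25
Reactants: 42 TBS ether
Product: 44 primary alcohol (vinyl converted into CH2CH2OH), via alkyl-9-BBN adduct 43 (not isolated)
Conditions: 9-BBN, THF, 0 °C to rt; then NaBO3·4H2O, H2O, rt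
Reagents that add atoms: sodium perborate, [Na+].[O-]OB=O
Why: Anti-Markovnikov hydroboration–oxidation of the terminal vinyl group; the conjugated, trisubstituted butenolide alkene and the esters should not react with 9-BBN under these conditions.

Step 26
Reactants: 44 primary alcohol
Product: 45 β-(methoxymethoxy) aldehyde
Conditions: Dess–Martin periodinane, CH2Cl2, rt
Reagents that add atoms: none
Why: Dess–Martin oxidation of the primary alcohol without base, which avoids β-elimination of the alkoxy group.

Step 27
Reactants: 45 β-(methoxymethoxy) aldehyde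
Product: 46 (Z)-δ-(methoxymethoxy) α,β-unsaturated methyl ester
Conditions: (CF3CH2O)2P(O)CH2CO2Me, KN(SiMe3)2, 18-crown-6, THF, −78 °C
Reagents that add atoms: methyl bis(2,2,2-trifluoroethyl)phosphonoacetate, COC(=O)CP(=O)(OCC(F)(F)F)OCC(F)(F)F
Why: Still–Gennari variant of the Horner–Wadsworth–Emmons olefination, whose electron-poor phosphonate under dissociating conditions should give the (Z)-enoate needed for lactonisation.

Step 28
Reactants: 46 (Z)-enoate
Product: 48 target, via seco hydroxy enoate 47 (not isolated)
Conditions: TFA/CH2Cl2/H2O (10:10:1), 0 °C to rt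
Reagents that add atoms: water, O
Why: Acidolysis removes the MOM ether, the TBS ether, the tert-butyl ester and the methyl acetal in one operation, the freed δ-hydroxyl lactonises onto the (Z)-enoate to the 5,6-dihydro-2H-pyran-2-one (six-membered ring preferred over the seven-membered alternative), and the lactol settles into its preferred epimer.

**Compound list**

1 | dimethyl fumarate | COC(=O)/C=C/C(=O)OC | starting material
2 | 2-[(trimethylsilyl)methyl]allyl acetate | CC(=O)OCC(=C)C[Si](C)(C)C | starting material
3 | (±)-dimethyl trans-4-methylenecyclopentane-1,2-dicarboxylate (one enantiomer drawn) | C=C1C[C@H](C(=O)OC)[C@@H](C(=O)OC)C1 | intermediate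
4 | B-alkyl-9-BBN adduct of 3 (not isolated) | C(B1C2CCCC1CCC2)C1C[C@H](C(=O)OC)[C@@H](C(=O)OC)C1 | intermediate
5 | (±)-dimethyl trans-4-(hydroxymethyl)cyclopentane-1,2-dicarboxylate | OCC1C[C@H](C(=O)OC)[C@@H](C(=O)OC)C1 | intermediate
6 | (±)-dimethyl trans-4-[(tert-butyldiphenylsilyloxy)methyl]cyclopentane-1,2-dicarboxylate | CC(C)(C)[Si](c1ccccc1)(c1ccccc1)OCC1C[C@H](C(=O)OC)[C@@H](C(=O)OC)C1 | intermediate
7 | dilithium bis-enolate of 6 (not isolated) | CC(C)(C)[Si](c1ccccc1)(c1ccccc1)OCC1CC(=C([O-])OC)C(=C([O-])OC)C1.[Li+].[Li+] | intermediate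
8 | dimethyl 4-[(tert-butyldiphenylsilyloxy)methyl]cyclopent-1-ene-1,2-dicarboxylate | CC(C)(C)[Si](c1ccccc1)(c1ccccc1)OCC1CC(C(=O)OC)=C(C(=O)OC)C1 | intermediate
9 | 4-[(tert-butyldiphenylsilyloxy)methyl]cyclopent-1-ene-1,2-dicarboxylic acid | CC(C)(C)[Si](c1ccccc1)(c1ccccc1)OCC1CC(C(=O)O)=C(C(=O)O)C1 | intermediate
10 | 4-[(tert-butyldiphenylsilyloxy)methyl]cyclopent-1-ene-1,2-dicarboxylic anhydride | CC(C)(C)[Si](c1ccccc1)(c1ccccc1)OCC1CC2=C(C1)C(=O)OC2=O | intermediate
11 | 3-sulfolene | O=S1(=O)CC=CC1 | starting material
12 | buta-1,3-diene (not isolated) | C=CC=C | intermediate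
13 | meso 8-[(tert-butyldiphenylsilyloxy)methyl]-cis-bicyclo[4.3.0]non-3-ene-1,6-dicarboxylic anhydride, arm cis to the anhydride carbonyls | C1[C@]2(C(=O)O4)C[C@@H](CO[Si](c3ccccc3)(c3ccccc3)C(C)(C)C)C[C@]2(C4=O)CC=C1 | intermediate
14 | meso 8-[(tert-butyldiphenylsilyloxy)methyl]-cis-bicyclo[4.3.0]non-3-ene-1,6-dicarboxylic acid, arm cis to both CO2H | C1[C@]2(C(=O)O)C[C@@H](CO[Si](c3ccccc3)(c3ccccc3)C(C)(C)C)C[C@]2(C(=O)O)CC=C1 | intermediate
15 | bromo γ-lactone acid (C2 carboxyl closed on C8, Br on C7 trans to the lactone oxygen, free C1 CO2H) | C1[C@]2(C(=O)O)C[C@@H](CO[Si](c3ccccc3)(c3ccccc3)C(C)(C)C)C[C@]2(C(=O)O4)C[C@@H]4[C@@H]1Br | intermediate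
16 | tert-butyl ester of 15 | C1[C@]2(C(=O)OC(C)(C)C)C[C@@H](CO[Si](c3ccccc3)(c3ccccc3)C(C)(C)C)C[C@]2(C(=O)O4)C[C@@H]4[C@@H]1Br | intermediate
17 | C7 hydroperoxide from 16 (not isolated) | C1[C@]2(C(=O)OC(C)(C)C)C[C@@H](CO[Si](c3ccccc3)(c3ccccc3)C(C)(C)C)C[C@]2(C(=O)O4)C[C@@H]4C1OO | intermediate
18 | C7 hydroxy lactone tert-butyl ester (epimer mixture at C7) | C1[C@]2(C(=O)OC(C)(C)C)C[C@@H](CO[Si](c3ccccc3)(c3ccccc3)C(C)(C)C)C[C@]2(C(=O)O4)C[C@@H]4C1O | intermediate
19 | C7 keto lactone tert-butyl ester (α-acyloxy ketone) | C1[C@]2(C(=O)OC(C)(C)C)C[C@@H](CO[Si](c3ccccc3)(c3ccccc3)C(C)(C)C)C[C@]2(C(=O)O4)C[C@@H]4C1=O | intermediate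
20 | seven-membered acylal lactone (oxygen between C7 and C8) | C1[C@]2(C(=O)OC(C)(C)C)C[C@@H](CO[Si](c3ccccc3)(c3ccccc3)C(C)(C)C)C[C@]2(C(=O)O4)C[C@@H]4OC1=O | intermediate
21 | lactol of the spiro γ-lactone with CH2CO2Me on C1 (not isolated) | COC(=O)C[C@]2(C(=O)OC(C)(C)C)C[C@@H](CO[Si](c3ccccc3)(c3ccccc3)C(C)(C)C)C[C@]2(C(=O)O4)CC4O | intermediate
22 | methyl acetal of 21 (5-methoxy spiro γ-lactone, CH2CO2Me and CO2tBu on C1) | COC(=O)C[C@]2(C(=O)OC(C)(C)C)C[C@@H](CO[Si](c3ccccc3)(c3ccccc3)C(C)(C)C)C[C@]2(C(=O)O4)CC4OC | intermediate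
23 | (S)-octane-1,2-diol | CCCCCC[C@H](O)CO | starting material
24 | (S)-1,2-bis(triethylsilyloxy)octane | CCCCCC[C@H](O[Si](CC)(CC)CC)CO[Si](CC)(CC)CC | intermediate
25 | alkoxysulfonium chloride from 24 (not isolated) | CCCCCC[C@H](O[Si](CC)(CC)CC)CO[S+](C)C.[Cl-] | intermediate
26 | (S)-2-(triethylsilyloxy)octanal | CCCCCC[C@H](O[Si](CC)(CC)CC)C=O | intermediate
27 | lithium enolate of the CH2CO2Me arm of 22 (not isolated) | [Li+].COC([O-])=C[C@]2(C(=O)OC(C)(C)C)C[C@@H](CO[Si](c3ccccc3)(c3ccccc3)C(C)(C)C)C[C@]2(C(=O)O4)CC4OC | intermediate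
28 | aldol adduct (β-hydroxy-γ-triethylsilyloxy methyl ester) | CCCCCC[C@H](O[Si](CC)(CC)CC)C(O)C(C(=O)OC)[C@]2(C(=O)OC(C)(C)C)C[C@@H](CO[Si](c3ccccc3)(c3ccccc3)C(C)(C)C)C[C@]2(C(=O)O4)CC4OC | intermediate
29 | β,γ-dihydroxy methyl ester (not isolated) | CCCCCC[C@H](O)C(O)C(C(=O)OC)[C@]2(C(=O)OC(C)(C)C)C[C@@H](CO[Si](c3ccccc3)(c3ccccc3)C(C)(C)C)C[C@]2(C(=O)O4)CC4OC | intermediate
30 | β-hydroxy γ-lactone | CCCCCC[C@H]1C(O)C([C@]2(C(=O)OC(C)(C)C)C[C@@H](CO[Si](c3ccccc3)(c3ccccc3)C(C)(C)C)C[C@]2(C(=O)O4)CC4OC)C(=O)O1 | intermediate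
31 | β-mesylate of 30 (not isolated) | CCCCCC[C@H]1C(OS(C)(=O)=O)C([C@]2(C(=O)OC(C)(C)C)C[C@@H](CO[Si](c3ccccc3)(c3ccccc3)C(C)(C)C)C[C@]2(C(=O)O4)CC4OC)C(=O)O1 | intermediate
32 | butenolide with C4 CH2OTBDPS | CCCCCC[C@H]1C=C([C@]2(C(=O)OC(C)(C)C)C[C@@H](CO[Si](c3ccccc3)(c3ccccc3)C(C)(C)C)C[C@]2(C(=O)O4)CC4OC)C(=O)O1 | intermediate
33 | butenolide with C4 CH2OH | CCCCCC[C@H]1C=C([C@]2(C(=O)OC(C)(C)C)C[C@@H](CO)C[C@]2(C(=O)O4)CC4OC)C(=O)O1 | intermediate
34 | butenolide with C4 CHO | CCCCCC[C@H]1C=C([C@]2(C(=O)OC(C)(C)C)C[C@@H](C=O)C[C@]2(C(=O)O4)CC4OC)C(=O)O1 | intermediate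
35 | allyl alcohol | C=CCO | starting material
36 | chloromethyl methyl ether | COCCl | starting material
37 | allyl methoxymethyl ether | C=CCOCOC | intermediate
38 | (Z)-3-(methoxymethoxy)allyllithium (not isolated) | [Li]C/C=C\OCOC | intermediate
39 | B-[(Z)-3-(methoxymethoxy)allyl]diisopinocampheylborane, Ipc from (−)-α-pinene (not isolated) | COCO/C=C\CB([C@H]1C[C@H]2C[C@@H]([C@@H]1C)C2(C)C)[C@H]1C[C@H]2C[C@@H]([C@@H]1C)C2(C)C | intermediate
40 | diisopinocampheylborinate of 41 (not isolated) | CCCCCC[C@H]1C=C([C@]2(C(=O)OC(C)(C)C)C[C@@H]([C@H](OB([C@H]5C[C@H]6C[C@@H]([C@@H]5C)C6(C)C)[C@H]5C[C@H]6C[C@@H]([C@@H]5C)C6(C)C)[C@@H](OCOC)C=C)C[C@]2(C(=O)O4)CC4OC)C(=O)O1 | intermediate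
41 | syn (S,S) homoallylic alcohol, C4–CH(OH)–CH(OMOM)–CH=CH2 | CCCCCC[C@H]1C=C([C@]2(C(=O)OC(C)(C)C)C[C@@H]([C@H](O)[C@@H](OCOC)C=C)C[C@]2(C(=O)O4)CC4OC)C(=O)O1 | intermediate
42 | TBS ether of 41 | CCCCCC[C@H]1C=C([C@]2(C(=O)OC(C)(C)C)C[C@@H]([C@H](O[Si](C)(C)C(C)(C)C)[C@@H](OCOC)C=C)C[C@]2(C(=O)O4)CC4OC)C(=O)O1 | intermediate
43 | alkyl-9-BBN adduct of 42 (not isolated) | CCCCCC[C@H]1C=C([C@]2(C(=O)OC(C)(C)C)C[C@@H]([C@H](O[Si](C)(C)C(C)(C)C)[C@@H](OCOC)CCB5C6CCCC5CCC6)C[C@]2(C(=O)O4)CC4OC)C(=O)O1 | intermediate
44 | primary alcohol, C4–CH(OTBS)–CH(OMOM)–CH2CH2OH | CCCCCC[C@H]1C=C([C@]2(C(=O)OC(C)(C)C)C[C@@H]([C@H](O[Si](C)(C)C(C)(C)C)[C@@H](OCOC)CCO)C[C@]2(C(=O)O4)CC4OC)C(=O)O1 | intermediate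
45 | aldehyde, C4–CH(OTBS)–CH(OMOM)–CH2CHO | CCCCCC[C@H]1C=C([C@]2(C(=O)OC(C)(C)C)C[C@@H]([C@H](O[Si](C)(C)C(C)(C)C)[C@@H](OCOC)CC=O)C[C@]2(C(=O)O4)CC4OC)C(=O)O1 | intermediate
46 | (Z)-enoate, C4–CH(OTBS)–CH(OMOM)–CH2–CH=CH–CO2Me | CCCCCC[C@H]1C=C([C@]2(C(=O)OC(C)(C)C)C[C@@H]([C@H](O[Si](C)(C)C(C)(C)C)[C@@H](OCOC)C/C=C\C(=O)OC)C[C@]2(C(=O)O4)CC4OC)C(=O)O1 | intermediate
47 | seco dihydroxy (Z)-enoate with free C1 CO2H and free lactol (not isolated) | CCCCCC[C@H]1C=C([C@]2(C(=O)O)C[C@@H]([C@H](O)[C@@H](O)C/C=C\C(=O)OC)C[C@]2(C(=O)O4)CC4O)C(=O)O1 | intermediate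
48 | target | CCCCCC[C@H]1C=C([C@]2(C(=O)O)C[C@@H]([C@H](O)[C@@H]3CC=CC(=O)O3)C[C@]23C[C@@H](O)OC3=O)C(=O)O1 | target

**Step count**

Total: 28 steps. Longest linear sequence: 25 steps (steps 1–14, 17–21 and 23–28); steps 15–16 and step 22 are side branches.

**Steps most likely to fail**

Step 9. The catalyst may discriminate poorly between the two enantiotopic carboxyl groups, for example because uncatalysed bromolactonisation competes. The fallback is classical resolution. It sets out from 14: NBS with NaHCO3 in THF/H2O gives 15 together with the mirror-image bromo lactone acid F1 as the racemate. Salt formation with enantiopure 1-phenylethylamine (whichever enantiomer gives the less soluble salt of 15) and crystallisation give the 1-phenylethylammonium salt F2. Acidification of F2 with dilute HCl returns to the route at 15.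

Step 13. The primary C6 may migrate instead of the acyloxy-bearing C8, or the hindered ketone may not be oxidised. The fallback is a ketol cleavage in place of oxygen insertion. It sets out from 19: LiOH in THF/H2O at 0 °C opens the bridged lactone to the α-hydroxy ketone acid F3. NaIO4 in THF/H2O cleaves the C7–C8 bond of the ketol, with C8 becoming the aldehyde and C7 the carboxylic acid. The aldehyde closes with the C2 carboxyl, giving the hydroxy lactone with a CH2CO2H arm F4. Camphorsulfonic acid with HC(OMe)3 in MeOH (the conditions of step 14) esterifies the arm and forms the methyl acetal, returning to the route at 22.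

Step 7. The cycloaddition may show poor facial selectivity, since the C4 arm is only 1,3 to the reacting carbons. The fallback sorts the epimers by lactonisation. It sets out from 13 as obtained together with its C8 epimer. Hydrolysis with NaOH and desilylation with Bu4NF give the meso hydroxymethyl diacid F5 and its C8 epimer. On warming with p-toluenesulfonic acid in toluene, only F5, whose arm is cis to the carboxyl groups, can close to the bridged δ-lactone acid F6. The epimer ends as the neutral C8-epimeric hydroxymethyl anhydride F7, which is removed by bicarbonate extraction of F6. Saponification of F6 with NaOH regenerates F5, and silylation with TBDPSCl and imidazole (silyl esters hydrolysed on work-up) returns to the route at 14.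

**Further compounds**

F1 | step 9 | mirror-image bromo γ-lactone acid (enantiomer of 15) | C1[C@@]2(C(=O)O)C[C@H](CO[Si](c3ccccc3)(c3ccccc3)C(C)(C)C)C[C@@]2(C(=O)O4)C[C@H]4[C@H]1Br
F2 | step 9 | 1-phenylethylammonium salt of 15 (configuration of the amine not encoded in the SMILES) | C1[C@]2(C(=O)[O-])C[C@@H](CO[Si](c3ccccc3)(c3ccccc3)C(C)(C)C)C[C@]2(C(=O)O4)C[C@@H]4[C@@H]1Br.CC([NH3+])c1ccccc1
F3 | step 13 | α-hydroxy ketone acid (C8–OH, C7=O, free C2 CO2H, tert-butyl ester at C1) | C1[C@]2(C(=O)OC(C)(C)C)C[C@@H](CO[Si](c3ccccc3)(c3ccccc3)C(C)(C)C)C[C@]2(C(=O)O)C[C@@H](O)C1=O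
F4 | step 13 | hydroxy spiro γ-lactone (lactol) with CH2CO2H arm on C1 | OC(=O)C[C@]2(C(=O)OC(C)(C)C)C[C@@H](CO[Si](c3ccccc3)(c3ccccc3)C(C)(C)C)C[C@]2(C(=O)O4)CC4O
F5 | step 7 | meso 8-(hydroxymethyl)-cis-bicyclo[4.3.0]non-3-ene-1,6-dicarboxylic acid, arm cis to both CO2H | C1[C@]2(C(=O)O)C[C@@H](CO)C[C@]2(C(=O)O)CC=C1
F6 | step 7 | bridged δ-lactone acid from F5 (racemic, one enantiomer drawn) | C1[C@]2(C(=O)O)C[C@@H](CO5)C[C@]2(C5=O)CC=C1
F7 | step 7 | C8-epimeric hydroxymethyl anhydride (arm trans to the anhydride carbonyls) | C1[C@]2(C(=O)O4)C[C@H](CO)C[C@]2(C4=O)CC=C1
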